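Ring A (C1, C2, C3, C4, C5, C10; drimane-type locants) is grown from a cyclopentanone by one-carbon ring expansion. A Carroll rearrangement moves the C6–O stereocentre of a 2-iodocyclohexenol to C10 and leaves a two-carbon isopropyl ketone arm; palladium-catalysed enolate alkenylation then joins the isopropyl carbon (C4) to the iodoalkene carbon (C5). The resulting 2,2-dimethylcyclopentanone (C10, C1, C3, C4, C5) has its C3 carbonyl between the quaternary C4 and the C1 methylene, and the key step uses this: (trimethylsilyl)diazomethane inserts C2 between C1 and C3 only. Selectride reduction and Mitsunobu etherification with isofraxidin complete the target.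

Key step: step 10

Remark on locants: C1 and C2 are the ring A methylenes (C1 on C10), C3 the carbinol carbon, C4 the gem-dimethyl carbon, C5=C6 the ring alkene (C5 at the ring fusion), C7 a CH2, C8 the CHMe carbon, C9 the quaternary carbon carrying CH3 and C11H2–O, C10 the ring-fusion CH.

Assumption: in step 1 the enantiomer of the phosphoramidite ligand is chosen so that the methyl group is delivered to the face that gives the (3S) enolate.

**Step 1**
Reactants: 1 2-methylcyclohex-2-en-1-one
Product: 3 trimethyl{[(3S)-2,3-dimethylcyclohex-1-en-1-yl]oxy}silane, via aluminium enolate 2 (not isolated)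
Conditions: Me3Al (1.4 equiv), CuTC (2 mol %), chiral binaphthol-derived phosphoramidite (4 mol %), Et2O, −30 °C; then TMSOTf, THF, −30 → 0 °C
Reagents that add atoms: trimethylaluminium C[Al](C)C; trimethylsilyl trifluoromethanesulfonate C[Si](C)(C)OS(=O)(=O)C(F)(F)F
Why: Copper-catalysed asymmetric conjugate addition should deliver methyl to one face of the enone under ligand control (C8, S), and O-silylation of the aluminium enolate fixes the enolate regiochemistry.

**Step 2**
Reactants: 3 trimethyl{[(3S)-2,3-dimethylcyclohex-1-en-1-yl]oxy}silane; 4 benzyl chloromethyl ether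
Product: 6 (2S,3S)-2-[(benzyloxy)methyl]-2,3-dimethylcyclohexan-1-one, via lithium enolate 5 (not isolated)
Conditions: MeLi (1.05 equiv), THF, 0 °C → rt; then 4, DMPU, −78 → −20 °C
Reagents that add atoms: none
Why: Si–O cleavage by MeLi should give the tetrasubstituted lithium enolate regiospecifically, and enolate C-alkylation by the reactive α-chloro ether should occur anti to the adjacent C8 methyl, setting quaternary C9 with the two methyl groups cis.

**Step 3**
Reactants: 6 (2S,3S)-2-[(benzyloxy)methyl]-2,3-dimethylcyclohexan-1-one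
Product: 7 (5S,6S)-6-[(benzyloxy)methyl]-5,6-dimethylcyclohex-1-en-1-yl trifluoromethanesulfonate
Conditions: KHMDS, THF, −78 °C; PhNTf2, −78 → 0 °C
Reagents that add atoms: N-phenylbis(trifluoromethanesulfonimide) O=S(=O)(N(c1ccccc1)S(=O)(=O)C(F)(F)F)C(F)(F)F
Why: Only C5 carries α-hydrogens, so enolate O-triflation should give a single enol triflate.

**Step 4**
Reactants: 7 (5S,6S)-6-[(benzyloxy)methyl]-5,6-dimethylcyclohex-1-en-1-yl trifluoromethanesulfonate
Product: 8 ({[(1R,6S)-1,6-dimethylcyclohex-2-en-1-yl]methoxy}methyl)benzene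
Conditions: Pd(OAc)2 (5 mol %), PPh3, HCO2H, n-Bu3N, DMF, 60 °C
Reagents that add atoms: none
Why: Palladium-catalysed formate reduction of the enol triflate (oxidative addition, decarboxylation of the formate, C–H reductive elimination) should give the C5=C10 alkene and leave the benzyl ether intact.

**Step 5**
Reactants: 8 ({[(1R,6S)-1,6-dimethylcyclohex-2-en-1-yl]methoxy}methyl)benzene
Product: 9 (4R,5S)-4-[(benzyloxy)methyl]-4,5-dimethylcyclohex-2-en-1-one
Conditions: CrO3, 3,5-dimethylpyrazole, CH2Cl2, −20 °C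
Reagents that add atoms: chromium trioxide O=[Cr](=O)=O
Why: Chromium(VI) allylic oxidation should turn the only allylic methylene (C6; the other allylic carbon, C9, is quaternary) into the enone carbonyl, oxygenation at the neopentylic C10 terminus being disfavoured.

**Step 6**
Reactants: 9 (4R,5S)-4-[(benzyloxy)methyl]-4,5-dimethylcyclohex-2-en-1-one
Product: 10 (4R,5S)-4-[(benzyloxy)methyl]-2-iodo-4,5-dimethylcyclohex-2-en-1-one
Conditions: I2, pyridine, CH2Cl2, 0 °C → rt
Reagents that add atoms: iodine II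
Why: α-Iodination of the enone by conjugate addition of pyridine, iodination of the enolate and elimination (Baylis–Hillman-type sequence) should place iodine on C5.

**Step 7**
Reactants: 10 (4R,5S)-4-[(benzyloxy)methyl]-2-iodo-4,5-dimethylcyclohex-2-en-1-one
Product: 11 (1R,4R,5S)-4-[(benzyloxy)methyl]-2-iodo-4,5-dimethylcyclohex-2-en-1-ol
Conditions: NaBH4, CeCl3·7H2O, MeOH, −40 °C
Reagents that add atoms: none
Why: Luche 1,2-reduction should deliver hydride to the face of the C6 carbonyl anti to the C8 methyl group, giving the allylic alcohol with C6–OH cis to that methyl.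

**Step 8**
Reactants: 11 (1R,4R,5S)-4-[(benzyloxy)methyl]-2-iodo-4,5-dimethylcyclohex-2-en-1-ol; 12 methyl 4-methyl-3-oxopentanoate
Product: 15 1-{(1S,5S,6R)-6-[(benzyloxy)methyl]-2-iodo-5,6-dimethylcyclohex-2-en-1-yl}-3-methylbutan-2-one, via allyl β-keto ester 13 (not isolated), via β-keto acid 14 (not isolated)
Conditions: 12 (4 equiv), Al(Oi-Pr)3 (5 mol %), o-dichlorobenzene, 140 → 185 °C, MeOH and CO2 removed
Reagents that add atoms: none
Why: In this Carroll rearrangement, transesterification, suprafacial [3,3] shift of the ester enol across the cyclohexene and decarboxylation should transfer the C6–O configuration to C10, so the new C10–C1 bond forms on the face the oxygen leaves (cis to both methyl groups, H10 cis to CH2OBn) while the alkene moves to C5=C6.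

**Step 9**
Reactants: 15 1-{(1S,5S,6R)-6-[(benzyloxy)methyl]-2-iodo-5,6-dimethylcyclohex-2-en-1-yl}-3-methylbutan-2-one
Product: 16 (6S,7R,7aR)-7-[(benzyloxy)methyl]-3,3,6,7-tetramethyl-1,3,5,6,7,7a-hexahydro-2H-inden-2-one
Conditions: Pd(PPh3)4 (10 mol %), t-BuOK (1.3 equiv), THF, rt → 45 °C
Reagents that add atoms: none
Why: Intramolecular palladium-catalysed α-alkenylation of the ketone enolate (oxidative addition into C5–I, C–C reductive elimination) should close the five-membered ring at the isopropyl carbon, the only enolate carbon that can reach C5, creating quaternary C4 and keeping the C5=C6 alkene in place.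

**Step 10**
Reactants: 16 (6S,7R,7aR)-7-[(benzyloxy)methyl]-3,3,6,7-tetramethyl-1,3,5,6,7,7a-hexahydro-2H-inden-2-one
Product: 18 (4aR,5R,6S)-5-[(benzyloxy)methyl]-1,1,5,6-tetramethyl-3,4,4a,5,6,7-hexahydronaphthalen-2(1H)-one, via α-silyl ketone 17 (not isolated)
Conditions: TMSCHN2 (1.5 equiv), BF3·OEt2 (1.5 equiv), CH2Cl2, −78 → −30 °C; then 1 M HCl, THF, rt
Reagents that add atoms: (trimethylsilyl)diazomethane C[Si](C)(C)C=[N+]=[N-]
Why: BF3 activates the C3 carbonyl, the nucleophilic carbon of TMSCHN2 adds to it, and in the resulting β-oxido diazonium species the C1–C3 bond migrates to the diazo carbon with loss of N2 (Tiffeneau–Demjanov-type 1,2-shift), so that this carbon becomes C2 of the six-membered ring C10–C1–C2–C3–C4–C5. The closest known reaction type is the Lewis-acid-promoted one-carbon homologation of cycloalkanones with (trimethylsilyl)diazomethane. No ring is closed in this step: the existing cyclopentanone ring (C10, C1, C3, C4, C5) is enlarged by insertion of one carbon. No new stereocentre is formed, and C10 is not enolisable, so its configuration is untouched. The step needs migration of C1 and not of C4 and it must stop after one insertion: the quaternary, alkenyl-substituted C4 is shielded, the bulky silyl group of the adduct turns away from it so that the C1–C3 bond lies anti to the leaving N2, and the α-silyl ketone 17 is too hindered to add a second equivalent. Acidic work-up removes the silyl group to give 18.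

**Step 11**
Reactants: 18 (4aR,5R,6S)-5-[(benzyloxy)methyl]-1,1,5,6-tetramethyl-3,4,4a,5,6,7-hexahydronaphthalen-2(1H)-one
Product: 19 (2S,4aR,5R,6S)-5-[(benzyloxy)methyl]-1,1,5,6-tetramethyl-1,2,3,4,4a,5,6,7-octahydronaphthalen-2-ol
Conditions: L-Selectride, THF, −78 → −40 °C; aq. NH4Cl
Reagents that add atoms: none
Why: The bulky trialkylborohydride should attack the C3 carbonyl of the ring A chair (H10 axial) from the equatorial direction, giving the axial alcohol trans to H10 (3S).

**Step 12**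
Reactants: 19 (2S,4aR,5R,6S)-5-[(benzyloxy)methyl]-1,1,5,6-tetramethyl-1,2,3,4,4a,5,6,7-octahydronaphthalen-2-ol
Product: 20 (2S,4aR,5R,6S)-5-(hydroxymethyl)-1,1,5,6-tetramethyl-1,2,3,4,4a,5,6,7-octahydronaphthalen-2-ol
Conditions: Li, liquid NH3, THF, −78 °C; NH4Cl
Reagents that add atoms: none
Why: Dissolving-metal (Birch-type) cleavage of the benzyl ether should free the primary alcohol, the isolated trisubstituted alkene and the secondary alcohol being inert.

**Step 13**
Reactants: 20 (2S,4aR,5R,6S)-5-(hydroxymethyl)-1,1,5,6-tetramethyl-1,2,3,4,4a,5,6,7-octahydronaphthalen-2-ol; 21 isofraxidin (7-hydroxy-6,8-dimethoxy-2H-chromen-2-one)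
Product: 22 7-{[(1R,2S,6S,8aR)-6-hydroxy-1,2,5,5-tetramethyl-1,2,3,5,6,7,8,8a-octahydronaphthalen-1-yl]methoxy}-6,8-dimethoxy-2H-chromen-2-one
Conditions: 21 (1.5 equiv), cyanomethylenetributylphosphorane (2 equiv), toluene, 110 °C
Reagents that add atoms: none
Why: In this Mitsunobu-type etherification the acidic phenol protonates the ylide, the primary hydroxyl is activated as an alkoxyphosphonium ion and displaced by the phenoxide at C11 (no stereocentre involved), whereas the secondary C3 hydroxyl next to quaternary C4 should not react.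

**Compound list**

1 | 2-methylcyclohex-2-en-1-one | CC1=CCCCC1=O | starting material
2 | dimethyl{[(3S)-2,3-dimethylcyclohex-1-en-1-yl]oxy}alumane | C[C@H]1CCCC(O[Al](C)C)=C1C | intermediate
3 | trimethyl{[(3S)-2,3-dimethylcyclohex-1-en-1-yl]oxy}silane | C[C@H]1CCCC(O[Si](C)(C)C)=C1C | intermediate
4 | benzyl chloromethyl ether | ClCOCc1ccccc1 | starting material
5 | lithium (3S)-2,3-dimethylcyclohex-1-en-1-olate | C[C@H]1CCCC([O-])=C1C.[Li+] | intermediate
6 | (2S,3S)-2-[(benzyloxy)methyl]-2,3-dimethylcyclohexan-1-one | O=C1CCC[C@H](C)[C@@]1(C)COCc1ccccc1 | intermediate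
7 | (5S,6S)-6-[(benzyloxy)methyl]-5,6-dimethylcyclohex-1-en-1-yl trifluoromethanesulfonate | O=S(=O)(OC1=CCC[C@H](C)[C@@]1(C)COCc1ccccc1)C(F)(F)F | intermediate
8 | ({[(1R,6S)-1,6-dimethylcyclohex-2-en-1-yl]methoxy}methyl)benzene | C1=CCC[C@H](C)[C@@]1(C)COCc1ccccc1 | intermediate
9 | (4R,5S)-4-[(benzyloxy)methyl]-4,5-dimethylcyclohex-2-en-1-one | O=C1C=C[C@](C)(COCc2ccccc2)[C@@H](C)C1 | intermediate
10 | (4R,5S)-4-[(benzyloxy)methyl]-2-iodo-4,5-dimethylcyclohex-2-en-1-one | O=C1C(I)=C[C@](C)(COCc2ccccc2)[C@@H](C)C1 | intermediate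
11 | (1R,4R,5S)-4-[(benzyloxy)methyl]-2-iodo-4,5-dimethylcyclohex-2-en-1-ol | O[C@H]1C(I)=C[C@](C)(COCc2ccccc2)[C@@H](C)C1 | intermediate
12 | methyl 4-methyl-3-oxopentanoate | COC(=O)CC(=O)C(C)C | starting material
13 | (1R,4R,5S)-4-[(benzyloxy)methyl]-2-iodo-4,5-dimethylcyclohex-2-en-1-yl 4-methyl-3-oxopentanoate | CC(C)C(=O)CC(=O)O[C@H]1C(I)=C[C@](C)(COCc2ccccc2)[C@@H](C)C1 | intermediate
14 | 2-{(1S,5S,6R)-6-[(benzyloxy)methyl]-2-iodo-5,6-dimethylcyclohex-2-en-1-yl}-4-methyl-3-oxopentanoic acid (either configuration at C2) | CC(C)C(=O)C(C(=O)O)[C@@H]1C(I)=CC[C@H](C)[C@@]1(C)COCc1ccccc1 | intermediate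
15 | 1-{(1S,5S,6R)-6-[(benzyloxy)methyl]-2-iodo-5,6-dimethylcyclohex-2-en-1-yl}-3-methylbutan-2-one | CC(C)C(=O)C[C@@H]1C(I)=CC[C@H](C)[C@@]1(C)COCc1ccccc1 | intermediate
16 | (6S,7R,7aR)-7-[(benzyloxy)methyl]-3,3,6,7-tetramethyl-1,3,5,6,7,7a-hexahydro-2H-inden-2-one | O=C1C[C@@H]2C(=CC[C@H](C)[C@@]2(C)COCc2ccccc2)C1(C)C | intermediate
17 | (4aR,5R,6S)-5-[(benzyloxy)methyl]-1,1,5,6-tetramethyl-3-(trimethylsilyl)-3,4,4a,5,6,7-hexahydronaphthalen-2(1H)-one (either configuration at C3) | O=C1C([Si](C)(C)C)C[C@@H]2C(=CC[C@H](C)[C@@]2(C)COCc2ccccc2)C1(C)C | intermediate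
18 | (4aR,5R,6S)-5-[(benzyloxy)methyl]-1,1,5,6-tetramethyl-3,4,4a,5,6,7-hexahydronaphthalen-2(1H)-one | O=C1CC[C@@H]2C(=CC[C@H](C)[C@@]2(C)COCc2ccccc2)C1(C)C | intermediate
19 | (2S,4aR,5R,6S)-5-[(benzyloxy)methyl]-1,1,5,6-tetramethyl-1,2,3,4,4a,5,6,7-octahydronaphthalen-2-ol | O[C@H]1CC[C@@H]2C(=CC[C@H](C)[C@@]2(C)COCc2ccccc2)C1(C)C | intermediate
20 | (2S,4aR,5R,6S)-5-(hydroxymethyl)-1,1,5,6-tetramethyl-1,2,3,4,4a,5,6,7-octahydronaphthalen-2-ol | O[C@H]1CC[C@@H]2C(=CC[C@H](C)[C@@]2(C)CO)C1(C)C | intermediate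
21 | isofraxidin (7-hydroxy-6,8-dimethoxy-2H-chromen-2-one) | COc1cc2ccc(=O)oc2c(OC)c1O | starting material
22 | 7-{[(1R,2S,6S,8aR)-6-hydroxy-1,2,5,5-tetramethyl-1,2,3,5,6,7,8,8a-octahydronaphthalen-1-yl]methoxy}-6,8-dimethoxy-2H-chromen-2-one | COc1cc2ccc(=O)oc2c(OC)c1OC[C@@]1(C)[C@@H]2CC[C@H](O)C(C)(C)C2=CC[C@@H]1C | target

**Step count**

Total steps: 13. Longest linear sequence: 13 steps (1 → 22); 4, 12 and 21 are bought.

**Steps most likely to fail**

Step 13. The neopentyl C11 centre may resist SN2 displacement of the alkoxyphosphonium ion, so that etherification stalls and the phenol is consumed in side reactions of the betaine. The fallback sets out from 20 and comes back at 22. Chemoselective sulfonylation of the primary hydroxyl (Tf2O, 2,6-di-tert-butyl-4-methylpyridine, CH2Cl2, −78 °C) should give [(1R,2S,6S,8aR)-6-hydroxy-1,2,5,5-tetramethyl-1,2,3,5,6,7,8,8a-octahydronaphthalen-1-yl]methyl trifluoromethanesulfonate F1. This sulfonate has no β-hydrogen for elimination and should be displaced by the caesium salt of 21 (Cs2CO3, DMF, 50 °C) to give 22.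

Step 10. Migration of the allylic quaternary carbon C4 in competition with C1, or a second insertion into the product, would erode regiocontrol. The fallback sets out from 16 and comes back at 18; it fixes the regiochemistry through the only possible enolate.
- Enolisation towards C1 and silylation (LDA, TMSCl, THF, −78 °C) gives {[(6S,7R,7aR)-7-[(benzyloxy)methyl]-3,3,6,7-tetramethyl-5,6,7,7a-tetrahydro-3H-inden-2-yl]oxy}trimethylsilane F2.
- Simmons–Smith-type cyclopropanation (Et2Zn, CH2I2, CH2Cl2, 0 °C) gives the siloxycyclopropane F3 (CH2 bridging C1 and C3 of F2).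
- FeCl3 in DMF cleaves the C1–C3 bond of the cyclopropane to the ring-enlarged (4aR,5R,6S)-5-[(benzyloxy)methyl]-4-chloro-1,1,5,6-tetramethyl-3,4,4a,5,6,7-hexahydronaphthalen-2(1H)-one F4.
- NaOAc in MeOH eliminates HCl to (4aR,5R,6S)-5-[(benzyloxy)methyl]-1,1,5,6-tetramethyl-4a,5,6,7-tetrahydronaphthalen-2(1H)-one F5.
- Conjugate reduction with [(Ph3P)CuH]6 (toluene, rt) gives 18.

Step 8. The thermal [3,3] shift may be too slow at the hindered C10 terminus, and long heating at 185 °C may degrade the iodoalkene before it rearranges. The fallback sets out from 11 and comes back at 15. Johnson–Claisen rearrangement with triethyl orthoacetate (cat. propionic acid, 140 °C) should give ethyl 2-{(1S,5S,6R)-6-[(benzyloxy)methyl]-2-iodo-5,6-dimethylcyclohex-2-en-1-yl}acetate F6 with the same chirality transfer. MeNHOMe·HCl and i-PrMgCl (THF, −20 °C) convert it into 2-{(1S,5S,6R)-6-[(benzyloxy)methyl]-2-iodo-5,6-dimethylcyclohex-2-en-1-yl}-N-methoxy-N-methylacetamide F7. Addition of i-PrMgCl (THF, −20 → 0 °C, cold enough to spare the iodoalkene) then gives 15.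

**Further compounds**

F1 | step 13 | [(1R,2S,6S,8aR)-6-hydroxy-1,2,5,5-tetramethyl-1,2,3,5,6,7,8,8a-octahydronaphthalen-1-yl]methyl trifluoromethanesulfonate | O[C@H]1CC[C@@H]2C(=CC[C@H](C)[C@@]2(C)COS(=O)(=O)C(F)(F)F)C1(C)C
F2 | step 10 | {[(6S,7R,7aR)-7-[(benzyloxy)methyl]-3,3,6,7-tetramethyl-5,6,7,7a-tetrahydro-3H-inden-2-yl]oxy}trimethylsilane | C[Si](C)(C)OC1=C[C@@H]2C(=CC[C@H](C)[C@@]2(C)COCc2ccccc2)C1(C)C
F3 | step 10 | siloxycyclopropane from F2 (CH2 bridging C1 and C3, trimethylsilyloxy on C3) | C[Si](C)(C)OC12CC1[C@@H]1C(=CC[C@H](C)[C@@]1(C)COCc1ccccc1)C2(C)C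
F4 | step 10 | (4aR,5R,6S)-5-[(benzyloxy)methyl]-4-chloro-1,1,5,6-tetramethyl-3,4,4a,5,6,7-hexahydronaphthalen-2(1H)-one | O=C1CC(Cl)[C@@H]2C(=CC[C@H](C)[C@@]2(C)COCc2ccccc2)C1(C)C
F5 | step 10 | (4aR,5R,6S)-5-[(benzyloxy)methyl]-1,1,5,6-tetramethyl-4a,5,6,7-tetrahydronaphthalen-2(1H)-one | O=C1C=C[C@@H]2C(=CC[C@H](C)[C@@]2(C)COCc2ccccc2)C1(C)C
F6 | step 8 | ethyl 2-{(1S,5S,6R)-6-[(benzyloxy)methyl]-2-iodo-5,6-dimethylcyclohex-2-en-1-yl}acetate | CCOC(=O)C[C@@H]1C(I)=CC[C@H](C)[C@@]1(C)COCc1ccccc1
F7 | step 8 | 2-{(1S,5S,6R)-6-[(benzyloxy)methyl]-2-iodo-5,6-dimethylcyclohex-2-en-1-yl}-N-methoxy-N-methylacetamide | CON(C)C(=O)C[C@@H]1C(I)=CC[C@H](C)[C@@]1(C)COCc1ccccc1
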